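All runs stem from a simulated flask from invented constants; the scatter is artificial.

- The number I reckoned with was 0.915: the fraction of the E charged that the flask uses up in 15 min if it keeps the pace of the grey run.

all flasks: E 0.20 M; L 78 mM (held)
- grey: D 1 mol%; run made earlier
- flask: D 0.5 mol%; time 15 min

grey run (percent of the E charged)

| time / min | G / % | Q / % | E / % |
|---|---|---|---|
| 0.333 | 2.0 | 0 | 97.9 |
| 0.500 | 1.9 | 0.8 | 95.6 |
| 0.833 | 6.4 | 0 | 94.4 |
| 1.33 | 6.3 | 0 | 90.9 |
| 2.00 | 8.6 | 0.8 | 87.8 |
| 3.00 | 13.5 | 0 | 82.4 |
| 5.00 | 21.4 | 0.7 | 69.5 |

(each reading ± 1 percentage point)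

- for G the Q are counted in
- at the start none of L is in solution
- J is what L becomes in solution
- no earlier run changes the charge of D; that part of a forecast is a guess

1. amount of G and Q together at 15 min, in percent of the E charged
2. concentration of J in solution at 15 min, in percent of saturation

- I took that pace from the last grey reading, 12.2 mM min⁻¹ of E lost. The reading at 3.00 min gave 11.7 mM min⁻¹, so the pace did not visibly slacken as E fell.
- My guess was that gas crossing into solution was the rate-limiting step. The pace of the flask then ignores the charge of D and J stays low, but no earlier run tests this.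
- The number counts E lost, not G formed, so it needed a partner. By its last reading the grey run kept 0.702 of its lost E as G and Q, above an even split, and so I reckoned 64.2% of G and Q for the flask.
- The forecast differed from my reckoning: it gave 32% of G and Q, with J at 75% of saturation, reasoning “if the rate scales with D”.
- The flask gave 61.6% of G and Q, with J at 7.11% of saturation.

    D + G ⇌ Q (K = 3.70 L mol⁻¹, k = 0.0360 L mol⁻¹ s⁻¹)
    G + D ⇌ X + D, rate k2*[D]*[G] forward; the back reaction follows from the equilibrium constant (K = 0.530, k = 5.70 L mol⁻¹ s⁻¹)
    L ⇌ J, rate k3*(csat - [J]) (kL = 0.00270 s⁻¹)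
    E + J + D → D + G (k = 2100 L² mol⁻² s⁻¹)

- The flask lost 90.1% of its E against the number's 91.5%, and a neighbour charged with 0.50 M of E, where the number falls to 36.6%, lost 37.8% of its E. Of what it lost, the flask charged with 0.20 M kept 0.683 as G and Q. That share stands high through the undoing of X into G: the run without that step ends at 19.0% of G and Q instead of 61.6%.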